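## The problem

The target 53 is a 36-membered macrolactone. A single C40 chain (C1 = lactone carbonyl, C40 = terminal methyl) is closed between C1 and the oxygen on C35, with methyl branches at C3 and C36, so that C36–C40 sit outside the ring as an (S)-hexan-2-yl group. There is no second ring to lean on, so the chain has to be grown from small pieces, and eleven stereocentres must be set: ten carbinols (C7, C9, C13, C17, C21, C25, C27, C29, C33, C35) and the methyl-bearing C36. Only the 1,3-pairs (C7/C9 syn, C25/C27 syn, C27/C29 anti, C33/C35 syn) and the C35/C36 anti pair are close enough for one centre to bias the next. The 1,5-related carbinols (C9/C13, C13/C17, C17/C21, C21/C25, C29/C33) are insulated by three methylenes, and each needs reagent or catalyst control. The fragile parts are the (Z)-trisubstituted enoate C1–C3 (Z-to-E drift on activation, conjugate addition), β-oxygenated aldehydes along the way (elimination), an α-methyl aldehyde at C35 (epimerisation at C36) and, in the free polyol, the lactone itself, which can migrate to a neighbouring hydroxyl; the hydroxyls therefore stay masked to the last step, and the C35 oxygen needs a group of its own. The feature that opens the central disconnection is that the C21 and C25 carbinols are 1,5-anti and flank exactly C22–C24: a three-carbon, doubly nucleophilic allyl unit between a C21 aldehyde and a C25 aldehyde can create both carbinols while joining two halves of similar size.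

## Retrosynthesis

**Lactone bond.** Target 53 is taken back to its nona-silyl ether 52, and the C1–O35 ester bond is cut to seco acid 50. A macrolactonisation is the obvious ring closure for a strain-free 36-membered ring. It asks that only the C35 hydroxyl be free, so C35 carries a PMB ether (removed from 48 to give 49) while every other hydroxyl is a TBS ether.

**C22–C23 saturation.** The fully silylated ester 48 comes from diol 47 and this from ene-diol 46. The (E)-C22=C23 bond and the two free hydroxyls in 46 are the trace of the coupling reaction, removed by diimide and silylation.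

**Key disconnection, C21–C22 and C24–C25.** Diol 46 is cut into west aldehyde 21 (C1–C21), allenylboronate 43 (C22–C24) and east aldehyde 39 (C25–C40). This cut is preferred to the other 1,5-pairs for three reasons.
- It is 1,5-anti, the relationship the E-selective double allylboration delivers.
- It divides the chain into halves of 21 and 16 carbons with four and five stereocentres; a cut at the other anti pair, C9/C13, would leave a C13–C40 piece carrying almost everything.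
- It creates two of the ten carbinols in the coupling itself.

The forward reaction must keep the order of addition (21 first, 39 second), give the E alkene, and tolerate the enoate and all ethers.

**C3–C4 bond.** Aldehyde 21 is traced through alcohol 20 and PMB ether 19 to terminal alkene 17 and iodoenoate 2. A B-alkyl Suzuki coupling takes the Z geometry from 2, itself one step from ynoate 1, and brings the enoate in only after all iridium- and rhodium-catalysed steps of the west half.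

**West chain by iteration.** Alkene 17 is unravelled carbinol by carbinol (17, 16, 15, 14, 13, 12, 11, 10, 9, 8, 7) to mono-protected pentanediol 4 (from 3). Each carbinol is one catalyst-controlled allylation with allyl acetate 5. Each (CH2)3 spacer is that allyl group plus one carbon from hydroformylation. The C7/C9 1,3-diol is an allyl group shortened by oxidative cleavage to aldehyde 15, which is allylated directly at the aldehyde oxidation level. The forward steps need only catalyst control, which suits the insulated 1,5-centres.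

**East chain by the same logic.** Aldehyde 39 goes back through 38, 37, 36, 35, 34, 33, 32, 31, 30 and 29 to homoallylic alcohol 28. The cleavage aldehydes 30 and 36 are each allylated in the step after they are made. Compound 28 is the allylation product of (S)-2-methylhexan-1-ol 26, made by Evans methylation (25) of the hexanoyl imide 24 from oxazolidinone 22 and hexanoyl chloride 23. Allylating 26 from the alcohol oxidation level avoids isolating the epimerisable aldehyde 27.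

**Linchpin.** Allenylboronate 43 comes in one operation from propargyl bromide 40.

## Roads not taken

**Alternative 1: Suzuki macrocyclisation at C3–C4.** The cut is the C3–C4 bond of the ring. The seco compound A1 carries the C35 (Z)-3-iodobut-2-enoate and a terminal C4=C5 alkene; hydroboration with 9-BBN and intramolecular coupling under Pd(dppf)Cl2 catalysis would give the nona-TBS macrolide A2, which is identical with 52.
- Merits: the hindered C35 ester is made intermolecularly with a small acid, and the Z geometry is bought with the iodoenoate and never exposed to acyl activation. In this respect it is better than the lactonisation chosen here.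
- Weak points: an sp3–sp2 coupling that closes a 36-membered ring at high dilution has to outrun protodeboronation, and the only permitted alkene in A1 is C4=C5, so the whole C4–C40 chain must first be built linearly. It says nothing about how the remote stereocentres are made.
- Comparison: the chosen plan sets against it a convergent union that creates C21 and C25, and it keeps this ring closure in reserve as the fallback for step 38.

**Alternative 2: silyl dithiane linchpin for C25–C29.** The cuts are C26–C27 and C27–C28. The lithiated silyl dithiane A3 would open west epoxide A4 at C26, silicon would migrate to the C25 oxygen, and the regenerated anion would open east epoxide A5 at C28, giving A6 in one flask.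
- Merits: a very reliable three-component union in which C25 and C29 arrive with the epoxides, with no stereocentre at risk in the coupling. In reliability of the union it is ahead of the chosen plan.
- Weak points: C27 arrives as a dithiane and must be unmasked and reduced with 1,3-control (anti to C29, syn to C25), which adds steps. The strongly basic conditions exclude the enoate, so C1–C3 must be added afterwards. The west epoxide A4 (C4–C26) still contains all the insulated 1,5-centres C9 to C25, which this disconnection does nothing to solve.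
- Comparison: the pieces are less balanced (23 against 13 carbons). The chosen plan offsets its riskier coupling by making two carbinols in it.

**Alternative 3: ring-closing metathesis at C19=C20.** The cut is C19=C20 in an ester-linked diene A7 (allyl on the C17 carbinol, vinyl on the C21 carbinol). The second-generation Grubbs catalyst would close the 36-membered ring to A8, whose alkene geometry is irrelevant because it is reduced.
- Merits: metathesis to large unstrained rings is dependable, the trisubstituted enoate is a spectator, and the ester is again made intermolecularly. As a ring closure it is probably more certain than either the lactonisation or the key coupling used here.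
- Weak points: the C35 ester must still be formed from the Z-enoic acid, so the isomerisation risk remains. The new alkene is flanked by an allylic silyl ether, which slows the catalyst. No stereocentre is created, so all eleven have to be installed beforehand, C21 and C25 included.
- Comparison: the chosen plan has the fragment union itself deliver C21 and C25.

Key step: step 33

Conventions: carbon numbers in the text are macrolide numbers (C1 lactone carbonyl to C40); locants in compound names are systematic. TBSO = (tert-butyldimethylsilyl)oxy, PMBO = (4-methoxybenzyl)oxy, Ipc = isopinocampheyl.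

Assumption: in the iridium-catalysed allylations (S)-Cl,MeO-BIPHEP is taken to deliver allyl to the same carbonyl face as the B-allylborane made from (+)-α-pinene, and the (R)-ligand to the other face. This correlation is recalled rather than derived; the configurations written for the products are the ones the route needs, and a reversed correlation would only exchange the ligand antipodes.

## Route

Step 1
Reactants: 1 methyl but-2-ynoate
Product: 2 methyl (Z)-3-iodobut-2-enoate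
Conditions: NaI, AcOH, 115 °C
Reagents that add atoms: sodium iodide, [Na+].[I-]
Why: Conjugate hydroiodination of an ynoate; iodide adds at C3 and the allenolate is protonated anti, which places iodine cis to the ester (Z).

Step 2
Reactants: 3 pentane-1,5-diol
Product: 4 5-(PMBO)pentan-1-ol
Conditions: NaH, THF, 0 °C; PMBCl, Bu4NI (cat.), reflux (diol in excess)
Reagents that add atoms: 4-methoxybenzyl chloride, COc1ccc(CCl)cc1
Why: Williamson etherification; the excess of diol keeps alkylation at the mono stage.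

Step 3
Reactants: 4 5-(PMBO)pentan-1-ol; 5 allyl acetate
Product: 7 (S)-8-(PMBO)oct-1-en-4-ol, via 5-(PMBO)pentanal 6 (not isolated)
Conditions: [Ir(cod)Cl]2 (cat.), (R)-Cl,MeO-BIPHEP, 4-Cl-3-NO2-C6H3CO2H, Cs2CO3, THF, 100 °C (sealed tube)
Reagents that add atoms: none
Why: Krische allylation from the alcohol oxidation level: the cyclometallated iridium catalyst dehydrogenates 4 to 6 and adds its π-allyl unit to one carbonyl face under ligand control, setting C17.

Step 4
Reactants: 7 (S)-8-(PMBO)oct-1-en-4-ol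
Product: 8 (S)-4-(TBSO)-8-(PMBO)oct-1-ene
Conditions: TBSOTf, 2,6-lutidine, CH2Cl2, −78 → 0 °C
Reagents that add atoms: tert-butyldimethylsilyl trifluoromethanesulfonate, CC(C)(C)[Si](C)(C)OS(=O)(=O)C(F)(F)F
Why: Standard silylation of a secondary alcohol with a silyl triflate and a hindered base; no stereocentre is touched.

Step 5
Reactants: 8 (S)-4-(TBSO)-8-(PMBO)oct-1-ene
Product: 9 (S)-5-(TBSO)-9-(PMBO)nonanal
Conditions: Rh(acac)(CO)2 (cat.), BIPHEPHOS, CO/H2 (1:1, 5 bar), THF, 60 °C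
Reagents that add atoms: carbon monoxide, [C-]#[O+]
Why: Linear-selective rhodium hydroformylation of a terminal alkene with a wide-bite-angle bisphosphite; it adds C13 as the aldehyde and leaves ethers untouched.

Step 6
Reactants: 9 (S)-5-(TBSO)-9-(PMBO)nonanal; 5 allyl acetate
Product: 10 (4S,8S)-8-(TBSO)-12-(PMBO)dodec-1-en-4-ol
Conditions: [Ir(cod)Cl]2 (cat.), (R)-Cl,MeO-BIPHEP, 4-Cl-3-NO2-C6H3CO2H, Cs2CO3, i-PrOH, THF, 100 °C (sealed tube)
Reagents that add atoms: none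
Why: Krische allylation from the aldehyde level with isopropanol as reductant; C13 is set by the ligand alone, the C17 centre being too remote to interfere.

Step 7
Reactants: 10 (4S,8S)-8-(TBSO)-12-(PMBO)dodec-1-en-4-ol
Product: 11 (4S,8S)-4,8-bis(TBSO)-12-(PMBO)dodec-1-ene
Conditions: TBSOTf, 2,6-lutidine, CH2Cl2, −78 → 0 °C
Reagents that add atoms: tert-butyldimethylsilyl trifluoromethanesulfonate, CC(C)(C)[Si](C)(C)OS(=O)(=O)C(F)(F)F
Why: Standard silylation of a secondary alcohol.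

Step 8
Reactants: 11 (4S,8S)-4,8-bis(TBSO)-12-(PMBO)dodec-1-ene
Product: 12 (5S,9S)-5,9-bis(TBSO)-13-(PMBO)tridecanal
Conditions: Rh(acac)(CO)2 (cat.), BIPHEPHOS, CO/H2 (1:1, 5 bar), THF, 60 °C
Reagents that add atoms: carbon monoxide, [C-]#[O+]
Why: Linear-selective hydroformylation as in step 5; it adds C9.

Step 9
Reactants: 12 (5S,9S)-5,9-bis(TBSO)-13-(PMBO)tridecanal; 5 allyl acetate
Product: 13 (4R,8R,12S)-8,12-bis(TBSO)-16-(PMBO)hexadec-1-en-4-ol
Conditions: [Ir(cod)Cl]2 (cat.), (S)-Cl,MeO-BIPHEP, 4-Cl-3-NO2-C6H3CO2H, Cs2CO3, i-PrOH, THF, 100 °C (sealed tube)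
Reagents that add atoms: none
Why: Krische allylation from the aldehyde level; the antipodal ligand sets C9 opposite in sense to C13 and C17, giving the 1,5-anti relation to C13.

Step 10
Reactants: 13 (4R,8R,12S)-8,12-bis(TBSO)-16-(PMBO)hexadec-1-en-4-ol
Product: 14 (4R,8S,12S)-4,8,12-tris(TBSO)-16-(PMBO)hexadec-1-ene
Conditions: TBSOTf, 2,6-lutidine, CH2Cl2, −78 → 0 °C
Reagents that add atoms: tert-butyldimethylsilyl trifluoromethanesulfonate, CC(C)(C)[Si](C)(C)OS(=O)(=O)C(F)(F)F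
Why: Standard silylation of a secondary alcohol.

Step 11
Reactants: 14 (4R,8S,12S)-4,8,12-tris(TBSO)-16-(PMBO)hexadec-1-ene
Product: 15 (3R,7S,11S)-3,7,11-tris(TBSO)-15-(PMBO)pentadecanal
Conditions: OsO4 (cat.), NaIO4, 2,6-lutidine, dioxane/H2O, rt
Reagents that add atoms: sodium periodate, [Na+].[O-]I(=O)(=O)=O
Why: Lemieux–Johnson cleavage of the terminal alkene (chosen over ozone because of the PMB ether) gives the C7 aldehyde; the β-silyloxy aldehyde is passed through a short silica pad and used at once, so that it is never stored.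

Step 12
Reactants: 15 (3R,7S,11S)-3,7,11-tris(TBSO)-15-(PMBO)pentadecanal; 5 allyl acetate
Product: 16 (4S,6R,10S,14S)-6,10,14-tris(TBSO)-18-(PMBO)octadec-1-en-4-ol
Conditions: [Ir(cod)Cl]2 (cat.), (S)-Cl,MeO-BIPHEP, 4-Cl-3-NO2-C6H3CO2H, Cs2CO3, i-PrOH, THF, 100 °C (sealed tube)
Reagents that add atoms: none
Why: Krische allylation from the aldehyde level with isopropanol as terminal reductant, as in steps 6 and 9; the ligand sets C7 syn to C9 under catalyst control, the β-silyloxy centre giving only weak 1,3-induction, and the substoichiometric carbonate, buffered by the nitrobenzoic acid, limits β-elimination.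

Step 13
Reactants: 16 (4S,6R,10S,14S)-6,10,14-tris(TBSO)-18-(PMBO)octadec-1-en-4-ol
Product: 17 (4S,6R,10S,14S)-4,6,10,14-tetrakis(TBSO)-18-(PMBO)octadec-1-ene
Conditions: TBSOTf, 2,6-lutidine, CH2Cl2, −78 → 0 °C
Reagents that add atoms: tert-butyldimethylsilyl trifluoromethanesulfonate, CC(C)(C)[Si](C)(C)OS(=O)(=O)C(F)(F)F
Why: Standard silylation of a secondary alcohol.

Step 14
Reactants: 17 (4S,6R,10S,14S)-4,6,10,14-tetrakis(TBSO)-18-(PMBO)octadec-1-ene; 2 methyl (Z)-3-iodobut-2-enoate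
Product: 19 methyl (2Z,7S,9R,13S,17S)-7,9,13,17-tetrakis(TBSO)-21-(PMBO)-3-methylhenicos-2-enoate, via B-alkyl-9-BBN 18 (not isolated)
Conditions: 9-BBN, THF, rt; then 2, Pd(dppf)Cl2 (cat.), AsPh3, Cs2CO3, DMF/H2O, rt
Reagents that add atoms: none
Why: Anti-Markovnikov hydroboration of the only alkene and B-alkyl Suzuki–Miyaura coupling with the β-iodoenoate; oxidative addition and reductive elimination retain the alkene geometry, so C3–C4 forms with C4 cis to the ester (Z).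

Step 15
Reactants: 19 methyl (2Z,7S,9R,13S,17S)-7,9,13,17-tetrakis(TBSO)-21-(PMBO)-3-methylhenicos-2-enoate
Product: 20 methyl (2Z,7S,9R,13S,17S)-7,9,13,17-tetrakis(TBSO)-21-hydroxy-3-methylhenicos-2-enoate
Conditions: DDQ, CH2Cl2/pH 7 buffer, 0 °C
Reagents that add atoms: none
Why: Oxidative cleavage of a PMB ether; silyl ethers and the electron-poor enoate are inert to DDQ.

Step 16
Reactants: 20 methyl (2Z,7S,9R,13S,17S)-7,9,13,17-tetrakis(TBSO)-21-hydroxy-3-methylhenicos-2-enoate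
Product: 21 methyl (2Z,7S,9R,13S,17R)-7,9,13,17-tetrakis(TBSO)-3-methyl-21-oxohenicos-2-enoate
Conditions: PhI(OAc)2, TEMPO (cat.), CH2Cl2, rt
Reagents that add atoms: none
Why: Oxoammonium-mediated oxidation of a primary alcohol to the aldehyde without over-oxidation; the C17 descriptor changes only because the priorities change.

Step 17
Reactants: 22 (S)-4-benzyloxazolidin-2-one; 23 hexanoyl chloride
Product: 24 (S)-4-benzyl-3-hexanoyloxazolidin-2-one
Conditions: n-BuLi, THF, −78 °C; then 23, −78 → 0 °C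
Reagents that add atoms: none
Why: N-Acylation of the lithiated Evans auxiliary.

Step 18
Reactants: 24 (S)-4-benzyl-3-hexanoyloxazolidin-2-one
Product: 25 (S)-4-benzyl-3-[(S)-2-methylhexanoyl]oxazolidin-2-one
Conditions: NaN(SiMe3)2, THF, −78 °C; MeI
Reagents that add atoms: iodomethane, CI
Why: Evans alkylation: the chelated Z-enolate is methylated on the face opposite the benzyl group, which with the butyl chain already in place gives the S configuration at C36.

Step 19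
Reactants: 25 (S)-4-benzyl-3-[(S)-2-methylhexanoyl]oxazolidin-2-one
Product: 26 (S)-2-methylhexan-1-ol
Conditions: LiBH4, H2O (1 equiv), Et2O, 0 °C
Reagents that add atoms: none
Why: Reductive removal of the auxiliary to the primary alcohol without epimerisation; the oxazolidinone is recovered.

Step 20
Reactants: 26 (S)-2-methylhexan-1-ol; 5 allyl acetate
Product: 28 (4R,5S)-5-methylnon-1-en-4-ol, via (S)-2-methylhexanal 27 (not isolated)
Conditions: [Ir(cod)Cl]2 (cat.), (R)-Cl,MeO-BIPHEP, 4-Cl-3-NO2-C6H3CO2H, Cs2CO3, THF, 100 °C (sealed tube)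
Reagents that add atoms: none
Why: Krische allylation of a β-stereogenic alcohol from the alcohol level; the epimerisable aldehyde 27 exists only transiently and the ligand, not the α-methyl group, sets C35 anti to the C36 methyl.

Step 21
Reactants: 28 (4R,5S)-5-methylnon-1-en-4-ol
Product: 29 (4R,5S)-4-(PMBO)-5-methylnon-1-ene
Conditions: NaH, DMF, 0 °C; PMBCl, Bu4NI (cat.), rt
Reagents that add atoms: 4-methoxybenzyl chloride, COc1ccc(CCl)cc1
Why: Williamson etherification; PMB is chosen for C35 because it cannot migrate under the later basic allylations and is removable beside nine silyl ethers.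

Step 22
Reactants: 29 (4R,5S)-4-(PMBO)-5-methylnon-1-ene
Product: 30 (3R,4S)-3-(PMBO)-4-methyloctanal
Conditions: OsO4 (cat.), NaIO4, 2,6-lutidine, dioxane/H2O, rt
Reagents that add atoms: sodium periodate, [Na+].[O-]I(=O)(=O)=O
Why: Lemieux–Johnson cleavage as in step 11 gives the C33 aldehyde; the PMB ether is untouched and the β-alkoxy aldehyde is carried on without storage.

Step 23
Reactants: 30 (3R,4S)-3-(PMBO)-4-methyloctanal; 5 allyl acetate
Product: 31 (4R,6R,7S)-6-(PMBO)-7-methylundec-1-en-4-ol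
Conditions: [Ir(cod)Cl]2 (cat.), (R)-Cl,MeO-BIPHEP, 4-Cl-3-NO2-C6H3CO2H, Cs2CO3, i-PrOH, THF, 100 °C (sealed tube)
Reagents that add atoms: none
Why: Krische allylation of a β-alkoxy aldehyde from the aldehyde level with isopropanol as reductant; catalyst control sets C33 syn to C35.

Step 24
Reactants: 31 (4R,6R,7S)-6-(PMBO)-7-methylundec-1-en-4-ol
Product: 32 (4R,6R,7S)-4-(TBSO)-6-(PMBO)-7-methylundec-1-ene
Conditions: TBSOTf, 2,6-lutidine, CH2Cl2, −78 → 0 °C
Reagents that add atoms: tert-butyldimethylsilyl trifluoromethanesulfonate, CC(C)(C)[Si](C)(C)OS(=O)(=O)C(F)(F)F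
Why: Standard silylation of a secondary alcohol.

Step 25
Reactants: 32 (4R,6R,7S)-4-(TBSO)-6-(PMBO)-7-methylundec-1-ene
Product: 33 (5R,7R,8S)-5-(TBSO)-7-(PMBO)-8-methyldodecanal
Conditions: Rh(acac)(CO)2 (cat.), BIPHEPHOS, CO/H2 (1:1, 5 bar), THF, 60 °C
Reagents that add atoms: carbon monoxide, [C-]#[O+]
Why: Linear-selective hydroformylation as in step 5; it adds C29.

Step 26
Reactants: 33 (5R,7R,8S)-5-(TBSO)-7-(PMBO)-8-methyldodecanal; 5 allyl acetate
Product: 34 (4S,8R,10R,11S)-8-(TBSO)-10-(PMBO)-11-methylpentadec-1-en-4-ol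
Conditions: [Ir(cod)Cl]2 (cat.), (R)-Cl,MeO-BIPHEP, 4-Cl-3-NO2-C6H3CO2H, Cs2CO3, i-PrOH, THF, 100 °C (sealed tube)
Reagents that add atoms: none
Why: Krische allylation from the aldehyde level; the ligand sets C29 (1,5-syn to C33), with no influence from the remote centres.

Step 27
Reactants: 34 (4S,8R,10R,11S)-8-(TBSO)-10-(PMBO)-11-methylpentadec-1-en-4-ol
Product: 35 (4S,8R,10R,11S)-4,8-bis(TBSO)-10-(PMBO)-11-methylpentadec-1-ene
Conditions: TBSOTf, 2,6-lutidine, CH2Cl2, −78 → 0 °C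
Reagents that add atoms: tert-butyldimethylsilyl trifluoromethanesulfonate, CC(C)(C)[Si](C)(C)OS(=O)(=O)C(F)(F)F
Why: Standard silylation of a secondary alcohol.

Step 28
Reactants: 35 (4S,8R,10R,11S)-4,8-bis(TBSO)-10-(PMBO)-11-methylpentadec-1-ene
Product: 36 (3S,7R,9R,10S)-3,7-bis(TBSO)-9-(PMBO)-10-methyltetradecanal
Conditions: OsO4 (cat.), NaIO4, 2,6-lutidine, dioxane/H2O, rt
Reagents that add atoms: sodium periodate, [Na+].[O-]I(=O)(=O)=O
Why: Lemieux–Johnson cleavage as in step 11 gives the C27 aldehyde, which is used at once.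

Step 29
Reactants: 36 (3S,7R,9R,10S)-3,7-bis(TBSO)-9-(PMBO)-10-methyltetradecanal; 5 allyl acetate
Product: 37 (4S,6S,10R,12R,13S)-6,10-bis(TBSO)-12-(PMBO)-13-methylheptadec-1-en-4-ol
Conditions: [Ir(cod)Cl]2 (cat.), (S)-Cl,MeO-BIPHEP, 4-Cl-3-NO2-C6H3CO2H, Cs2CO3, i-PrOH, THF, 100 °C (sealed tube)
Reagents that add atoms: none
Why: Krische allylation of a β-silyloxy aldehyde from the aldehyde level with isopropanol as reductant; the ligand sets C27 anti to C29, overriding any small bias from the β-silyloxy centre.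

Step 30
Reactants: 37 (4S,6S,10R,12R,13S)-6,10-bis(TBSO)-12-(PMBO)-13-methylheptadec-1-en-4-ol
Product: 38 (4S,6S,10R,12R,13S)-4,6,10-tris(TBSO)-12-(PMBO)-13-methylheptadec-1-ene
Conditions: TBSOTf, 2,6-lutidine, CH2Cl2, −78 → 0 °C
Reagents that add atoms: tert-butyldimethylsilyl trifluoromethanesulfonate, CC(C)(C)[Si](C)(C)OS(=O)(=O)C(F)(F)F
Why: Standard silylation of a secondary alcohol.

Step 31
Reactants: 38 (4S,6S,10R,12R,13S)-4,6,10-tris(TBSO)-12-(PMBO)-13-methylheptadec-1-ene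
Product: 39 (3R,5S,9R,11R,12S)-3,5,9-tris(TBSO)-11-(PMBO)-12-methylhexadecanal
Conditions: OsO4 (cat.), NaIO4, 2,6-lutidine, dioxane/H2O, rt
Reagents that add atoms: sodium periodate, [Na+].[O-]I(=O)(=O)=O
Why: Lemieux–Johnson cleavage gives the C25 aldehyde directly; it is used at once because β-silyloxy aldehydes eliminate on standing.

Step 32
Reactants: 40 propargyl bromide
Product: 43 2-(propa-1,2-dien-1-yl)-5,5-dimethyl-1,3,2-dioxaborinane, via allenylmagnesium bromide 41 (not isolated), via allenylboronic acid 42 (not isolated)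
Conditions: Mg, HgCl2 (cat.), Et2O, 0 °C; B(OMe)3, −78 °C; aq. HCl; neopentyl glycol, MgSO4, rt
Reagents that add atoms: trimethyl borate, COB(OC)OC; neopentyl glycol, OCC(C)(C)CO
Why: The propargyl/allenyl Grignard reagent is borylated to the allenylboronate, hydrolysed and re-esterified with the unhindered 1,3-diol, whose small boronate ring is what later permits the E-selective second allylboration.

Step 33
Reactants: 43 2-(propa-1,2-dien-1-yl)-5,5-dimethyl-1,3,2-dioxaborinane; 21 methyl (2Z,7S,9R,13S,17R)-7,9,13,17-tetrakis(TBSO)-3-methyl-21-oxohenicos-2-enoate; 39 (3R,5S,9R,11R,12S)-3,5,9-tris(TBSO)-11-(PMBO)-12-methylhexadecanal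
Product: 46 methyl (2Z,7S,9R,13S,17S,21R,22E,25S,27S,29S,33R,35R,36S)-7,9,13,17,27,29,33-heptakis(TBSO)-21,25-dihydroxy-35-(PMBO)-3,36-dimethyltetraconta-2,22-dienoate, via γ-boryl allylborane 44 (not isolated), via C21 borinate allylboronate 45 (not isolated)
Conditions: (dIpc)2BH [from (+)-α-pinene], Et2O, −25 → 0 °C; 21, −78 °C; 39 (limiting), −78 °C → rt; aq. NaHCO3, H2O2
Reagents that add atoms: none
Why: Hydroboration of the terminal C=C of allene 43, with equilibration at 0 °C by 1,3-boratropic shifts, gives the (E)-γ-boryl allylborane 44. At −78 °C only its dialkylborane end reacts: it allylates 21 through a chair transition state and forms C21–C22, the Ipc groups from (+)-α-pinene selecting the carbonyl face that gives 21R and the E geometry placing the C22 boronate anti to the C21 oxygen (45). Intermediate 45 is an α-substituted allylboronate that adds to 39 on warming through a second chair with its α-substituent equatorial, which the small neopentyl glycol boronate allows; this forms C24–C25 with an E C22=C23 bond and relays the C22 configuration to C25 (25S, hence 1,5-anti). The closest known reaction type is the one-pot double allylboration of two different aldehydes with an in situ γ-boryl allylborane, established for (E)-1,5-anti-ene-diols and applied here to two elaborated aldehydes. No ring is formed, so no mode of ring closure arises. The order of addition is secured by the large reactivity gap between the allyldialkylborane and the allylboronate, with 21 added first and 39 second as the limiting partner. C21 is under reagent control and C25 under 1,3-chirality transfer, against which the C27 silyloxy group offers only weak 1,3-induction in a closed transition state. The ester, enoate, silyl and PMB ethers are inert to allylboron reagents and to the buffered peroxide work-up.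

Step 34
Reactants: 46 methyl (2Z,7S,9R,13S,17S,21R,22E,25S,27S,29S,33R,35R,36S)-7,9,13,17,27,29,33-heptakis(TBSO)-21,25-dihydroxy-35-(PMBO)-3,36-dimethyltetraconta-2,22-dienoate
Product: 47 methyl (2Z,7S,9R,13S,17S,21S,25S,27S,29S,33R,35R,36S)-7,9,13,17,27,29,33-heptakis(TBSO)-21,25-dihydroxy-35-(PMBO)-3,36-dimethyltetracont-2-enoate
Conditions: 2-NO2C6H4SO2NHNH2, Et3N, CH2Cl2, rt
Reagents that add atoms: none
Why: Diimide reduction: concerted syn transfer of H2 to the unhindered disubstituted C22=C23 bond is far faster than to the trisubstituted conjugated enoate, and no hydrogenolysis of the PMB ether can occur; the C21 descriptor changes only through priorities.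

Step 35
Reactants: 47 methyl (2Z,7S,9R,13S,17S,21S,25S,27S,29S,33R,35R,36S)-7,9,13,17,27,29,33-heptakis(TBSO)-21,25-dihydroxy-35-(PMBO)-3,36-dimethyltetracont-2-enoate
Product: 48 methyl (2Z,7S,9R,13S,17R,21R,25S,27S,29S,33R,35R,36S)-7,9,13,17,21,25,27,29,33-nonakis(TBSO)-35-(PMBO)-3,36-dimethyltetracont-2-enoate
Conditions: TBSOTf, 2,6-lutidine, CH2Cl2, −78 → 0 °C
Reagents that add atoms: tert-butyldimethylsilyl trifluoromethanesulfonate, CC(C)(C)[Si](C)(C)OS(=O)(=O)C(F)(F)F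
Why: Standard bis-silylation of two secondary alcohols; all carbinols except C35 are now TBS ethers.

Step 36
Reactants: 48 methyl (2Z,7S,9R,13S,17R,21R,25S,27S,29S,33R,35R,36S)-7,9,13,17,21,25,27,29,33-nonakis(TBSO)-35-(PMBO)-3,36-dimethyltetracont-2-enoate
Product: 49 methyl (2Z,7S,9R,13S,17R,21R,25S,27S,29S,33R,35R,36S)-7,9,13,17,21,25,27,29,33-nonakis(TBSO)-35-hydroxy-3,36-dimethyltetracont-2-enoate
Conditions: DDQ, CH2Cl2/pH 7 buffer, 0 °C → rt
Reagents that add atoms: none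
Why: Oxidative PMB cleavage frees only the C35 hydroxyl; TBS ethers and the enoate do not react with DDQ.

Step 37
Reactants: 49 methyl (2Z,7S,9R,13S,17R,21R,25S,27S,29S,33R,35R,36S)-7,9,13,17,21,25,27,29,33-nonakis(TBSO)-35-hydroxy-3,36-dimethyltetracont-2-enoate
Product: 50 (2Z,7S,9R,13S,17R,21R,25S,27S,29S,33R,35R,36S)-7,9,13,17,21,25,27,29,33-nonakis(TBSO)-35-hydroxy-3,36-dimethyltetracont-2-enoic acid
Conditions: LiOH, THF/MeOH/H2O, 45 °C; then aq. HCl to pH 4, 0 °C
Reagents that add atoms: lithium hydroxide, [Li+].[OH-]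
Why: Saponification of the methyl ester; secondary TBS ethers survive aqueous hydroxide, and the β,β-disubstituted enoate resists conjugate addition.

Step 38
Reactants: 50 (2Z,7S,9R,13S,17R,21R,25S,27S,29S,33R,35R,36S)-7,9,13,17,21,25,27,29,33-nonakis(TBSO)-35-hydroxy-3,36-dimethyltetracont-2-enoic acid
Product: 52 (2Z,7S,9R,13S,17R,21R,25S,27S,29S,33R,35R,36S)-7,9,13,17,21,25,27,29,33-nonakis(TBSO)-3,36-dimethyltetracont-2-en-35-olide, via mixed anhydride 51 (not isolated)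
Conditions: 2,4,6-Cl3C6H2COCl, Et3N, THF, rt; then DMAP, toluene, 60 °C, slow addition at high dilution
Reagents that add atoms: none
Why: Yamaguchi macrolactonisation: the mixed anhydride is attacked by DMAP at the less hindered enoyl carbonyl and the acylpyridinium is captured by the only free hydroxyl (C35); a 36-membered ring has no strain penalty, and dilution suppresses oligomers.

Step 39
Reactants: 52 (2Z,7S,9R,13S,17R,21R,25S,27S,29S,33R,35R,36S)-7,9,13,17,21,25,27,29,33-nonakis(TBSO)-3,36-dimethyltetracont-2-en-35-olide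
Product: 53 (2Z,7S,9R,13S,17R,21R,25S,27S,29S,33R,35R,36S)-7,9,13,17,21,25,27,29,33-nonahydroxy-3,36-dimethyltetracont-2-en-35-olide (CNP0126363.4)
Conditions: HF·pyridine, pyridine, THF, 0 °C → rt
Reagents that add atoms: none
Why: Global fluoride-mediated desilylation under buffered, mildly acidic conditions that leave the lactone and the Z-enoate in place.

## Compound list

1 | methyl but-2-ynoate | CC#CC(=O)OC | starting material
2 | methyl (Z)-3-iodobut-2-enoate | I/C(C)=C\C(=O)OC | intermediate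
3 | pentane-1,5-diol | OCCCCCO | starting material
4 | 5-(PMBO)pentan-1-ol | COc1ccc(COCCCCCO)cc1 | intermediate
5 | allyl acetate | C=CCOC(C)=O | starting material
6 | 5-(PMBO)pentanal | COc1ccc(COCCCCC=O)cc1 | intermediate (not isolated)
7 | (S)-8-(PMBO)oct-1-en-4-ol | COc1ccc(COCCCC[C@H](O)CC=C)cc1 | intermediate
8 | (S)-4-(TBSO)-8-(PMBO)oct-1-ene | COc1ccc(COCCCC[C@H](O[Si](C)(C)C(C)(C)C)CC=C)cc1 | intermediate
9 | (S)-5-(TBSO)-9-(PMBO)nonanal | COc1ccc(COCCCC[C@H](O[Si](C)(C)C(C)(C)C)CCCC=O)cc1 | intermediate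
10 | (4S,8S)-8-(TBSO)-12-(PMBO)dodec-1-en-4-ol | COc1ccc(COCCCC[C@H](O[Si](C)(C)C(C)(C)C)CCC[C@H](O)CC=C)cc1 | intermediate
11 | (4S,8S)-4,8-bis(TBSO)-12-(PMBO)dodec-1-ene | COc1ccc(COCCCC[C@H](O[Si](C)(C)C(C)(C)C)CCC[C@H](O[Si](C)(C)C(C)(C)C)CC=C)cc1 | intermediate
12 | (5S,9S)-5,9-bis(TBSO)-13-(PMBO)tridecanal | COc1ccc(COCCCC[C@H](O[Si](C)(C)C(C)(C)C)CCC[C@H](O[Si](C)(C)C(C)(C)C)CCCC=O)cc1 | intermediate
13 | (4R,8R,12S)-8,12-bis(TBSO)-16-(PMBO)hexadec-1-en-4-ol | COc1ccc(COCCCC[C@H](O[Si](C)(C)C(C)(C)C)CCC[C@H](O[Si](C)(C)C(C)(C)C)CCC[C@@H](O)CC=C)cc1 | intermediate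
14 | (4R,8S,12S)-4,8,12-tris(TBSO)-16-(PMBO)hexadec-1-ene | COc1ccc(COCCCC[C@H](O[Si](C)(C)C(C)(C)C)CCC[C@H](O[Si](C)(C)C(C)(C)C)CCC[C@@H](O[Si](C)(C)C(C)(C)C)CC=C)cc1 | intermediate
15 | (3R,7S,11S)-3,7,11-tris(TBSO)-15-(PMBO)pentadecanal (C7 aldehyde) | COc1ccc(COCCCC[C@H](O[Si](C)(C)C(C)(C)C)CCC[C@H](O[Si](C)(C)C(C)(C)C)CCC[C@@H](O[Si](C)(C)C(C)(C)C)CC=O)cc1 | intermediate
16 | (4S,6R,10S,14S)-6,10,14-tris(TBSO)-18-(PMBO)octadec-1-en-4-ol | COc1ccc(COCCCC[C@H](O[Si](C)(C)C(C)(C)C)CCC[C@H](O[Si](C)(C)C(C)(C)C)CCC[C@@H](O[Si](C)(C)C(C)(C)C)C[C@@H](O)CC=C)cc1 | intermediate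
17 | (4S,6R,10S,14S)-4,6,10,14-tetrakis(TBSO)-18-(PMBO)octadec-1-ene | COc1ccc(COCCCC[C@H](O[Si](C)(C)C(C)(C)C)CCC[C@H](O[Si](C)(C)C(C)(C)C)CCC[C@@H](O[Si](C)(C)C(C)(C)C)C[C@@H](O[Si](C)(C)C(C)(C)C)CC=C)cc1 | intermediate
18 | 9-[(4S,6R,10S,14S)-4,6,10,14-tetrakis(TBSO)-18-(PMBO)octadecyl]-9-borabicyclo[3.3.1]nonane | COc1ccc(COCCCC[C@H](O[Si](C)(C)C(C)(C)C)CCC[C@H](O[Si](C)(C)C(C)(C)C)CCC[C@@H](O[Si](C)(C)C(C)(C)C)C[C@@H](O[Si](C)(C)C(C)(C)C)CCCB2C3CCCC2CCC3)cc1 | intermediate (not isolated)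
19 | methyl (2Z,7S,9R,13S,17S)-7,9,13,17-tetrakis(TBSO)-21-(PMBO)-3-methylhenicos-2-enoate | COc1ccc(COCCCC[C@H](O[Si](C)(C)C(C)(C)C)CCC[C@H](O[Si](C)(C)C(C)(C)C)CCC[C@@H](O[Si](C)(C)C(C)(C)C)C[C@@H](O[Si](C)(C)C(C)(C)C)CCC/C(C)=C\C(=O)OC)cc1 | intermediate
20 | methyl (2Z,7S,9R,13S,17S)-7,9,13,17-tetrakis(TBSO)-21-hydroxy-3-methylhenicos-2-enoate | OCCCC[C@H](O[Si](C)(C)C(C)(C)C)CCC[C@H](O[Si](C)(C)C(C)(C)C)CCC[C@@H](O[Si](C)(C)C(C)(C)C)C[C@@H](O[Si](C)(C)C(C)(C)C)CCC/C(C)=C\C(=O)OC | intermediate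
21 | methyl (2Z,7S,9R,13S,17R)-7,9,13,17-tetrakis(TBSO)-3-methyl-21-oxohenicos-2-enoate (west aldehyde, C1–C21) | O=CCCC[C@H](O[Si](C)(C)C(C)(C)C)CCC[C@H](O[Si](C)(C)C(C)(C)C)CCC[C@@H](O[Si](C)(C)C(C)(C)C)C[C@@H](O[Si](C)(C)C(C)(C)C)CCC/C(C)=C\C(=O)OC | intermediate
22 | (S)-4-benzyloxazolidin-2-one | O=C1N[C@@H](Cc2ccccc2)CO1 | starting material
23 | hexanoyl chloride | CCCCCC(Cl)=O | starting material
24 | (S)-4-benzyl-3-hexanoyloxazolidin-2-one | CCCCCC(=O)N1[C@@H](Cc2ccccc2)COC1=O | intermediate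
25 | (S)-4-benzyl-3-[(S)-2-methylhexanoyl]oxazolidin-2-one | CCCC[C@H](C)C(=O)N1[C@@H](Cc2ccccc2)COC1=O | intermediate
26 | (S)-2-methylhexan-1-ol | CCCC[C@H](C)CO | intermediate
27 | (S)-2-methylhexanal | CCCC[C@H](C)C=O | intermediate (not isolated)
28 | (4R,5S)-5-methylnon-1-en-4-ol | CCCC[C@H](C)[C@H](O)CC=C | intermediate
29 | (4R,5S)-4-(PMBO)-5-methylnon-1-ene | CCCC[C@H](C)[C@H](OCc1ccc(OC)cc1)CC=C | intermediate
30 | (3R,4S)-3-(PMBO)-4-methyloctanal (C33 aldehyde) | CCCC[C@H](C)[C@H](OCc1ccc(OC)cc1)CC=O | intermediate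
31 | (4R,6R,7S)-6-(PMBO)-7-methylundec-1-en-4-ol | CCCC[C@H](C)[C@H](OCc1ccc(OC)cc1)C[C@H](O)CC=C | intermediate
32 | (4R,6R,7S)-4-(TBSO)-6-(PMBO)-7-methylundec-1-ene | CCCC[C@H](C)[C@H](OCc1ccc(OC)cc1)C[C@H](O[Si](C)(C)C(C)(C)C)CC=C | intermediate
33 | (5R,7R,8S)-5-(TBSO)-7-(PMBO)-8-methyldodecanal | CCCC[C@H](C)[C@H](OCc1ccc(OC)cc1)C[C@H](O[Si](C)(C)C(C)(C)C)CCCC=O | intermediate
34 | (4S,8R,10R,11S)-8-(TBSO)-10-(PMBO)-11-methylpentadec-1-en-4-ol | CCCC[C@H](C)[C@H](OCc1ccc(OC)cc1)C[C@H](O[Si](C)(C)C(C)(C)C)CCC[C@H](O)CC=C | intermediate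
35 | (4S,8R,10R,11S)-4,8-bis(TBSO)-10-(PMBO)-11-methylpentadec-1-ene | CCCC[C@H](C)[C@H](OCc1ccc(OC)cc1)C[C@H](O[Si](C)(C)C(C)(C)C)CCC[C@H](O[Si](C)(C)C(C)(C)C)CC=C | intermediate
36 | (3S,7R,9R,10S)-3,7-bis(TBSO)-9-(PMBO)-10-methyltetradecanal (C27 aldehyde) | CCCC[C@H](C)[C@H](OCc1ccc(OC)cc1)C[C@H](O[Si](C)(C)C(C)(C)C)CCC[C@H](O[Si](C)(C)C(C)(C)C)CC=O | intermediate
37 | (4S,6S,10R,12R,13S)-6,10-bis(TBSO)-12-(PMBO)-13-methylheptadec-1-en-4-ol | CCCC[C@H](C)[C@H](OCc1ccc(OC)cc1)C[C@H](O[Si](C)(C)C(C)(C)C)CCC[C@H](O[Si](C)(C)C(C)(C)C)C[C@@H](O)CC=C | intermediate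
38 | (4S,6S,10R,12R,13S)-4,6,10-tris(TBSO)-12-(PMBO)-13-methylheptadec-1-ene | CCCC[C@H](C)[C@H](OCc1ccc(OC)cc1)C[C@H](O[Si](C)(C)C(C)(C)C)CCC[C@H](O[Si](C)(C)C(C)(C)C)C[C@@H](O[Si](C)(C)C(C)(C)C)CC=C | intermediate
39 | (3R,5S,9R,11R,12S)-3,5,9-tris(TBSO)-11-(PMBO)-12-methylhexadecanal (east aldehyde, C25–C40) | CCCC[C@H](C)[C@H](OCc1ccc(OC)cc1)C[C@H](O[Si](C)(C)C(C)(C)C)CCC[C@H](O[Si](C)(C)C(C)(C)C)C[C@@H](O[Si](C)(C)C(C)(C)C)CC=O | intermediate
40 | propargyl bromide | C#CCBr | starting material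
41 | allenylmagnesium bromide | C=C=C[Mg]Br | intermediate (not isolated)
42 | allenylboronic acid | C=C=CB(O)O | intermediate (not isolated)
43 | 2-(propa-1,2-dien-1-yl)-5,5-dimethyl-1,3,2-dioxaborinane | C=C=CB1OCC(C)(C)CO1 | intermediate
44 | [(E)-3-(5,5-dimethyl-1,3,2-dioxaborinan-2-yl)prop-2-en-1-yl]bis(isopinocampheyl)borane, Ipc from (+)-α-pinene (γ-boryl allylborane) | CC1(C)COB(/C=C/CB([C@@H]2C[C@@H]3C[C@H]([C@H]2C)C3(C)C)[C@@H]2C[C@@H]3C[C@H]([C@H]2C)C3(C)C)OC1 | intermediate (not isolated)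
45 | methyl (2Z)-21-{[bis(isopinocampheyl)boryl]oxy}-22-(5,5-dimethyl-1,3,2-dioxaborinan-2-yl)-7,9,13,17-tetrakis(TBSO)-3-methyltetracosa-2,23-dienoate, 21,22-anti, configured as in the SMILES (C21 borinate allylboronate) | C=C[C@H](B1OCC(C)(C)CO1)[C@H](OB([C@@H]1C[C@@H]2C[C@H]([C@H]1C)C2(C)C)[C@@H]1C[C@@H]2C[C@H]([C@H]1C)C2(C)C)CCC[C@H](O[Si](C)(C)C(C)(C)C)CCC[C@H](O[Si](C)(C)C(C)(C)C)CCC[C@@H](O[Si](C)(C)C(C)(C)C)C[C@@H](O[Si](C)(C)C(C)(C)C)CCC/C(C)=C\C(=O)OC | intermediate (not isolated)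
46 | methyl (2Z,7S,9R,13S,17S,21R,22E,25S,27S,29S,33R,35R,36S)-7,9,13,17,27,29,33-heptakis(TBSO)-21,25-dihydroxy-35-(PMBO)-3,36-dimethyltetraconta-2,22-dienoate | CCCC[C@H](C)[C@H](OCc1ccc(OC)cc1)C[C@H](O[Si](C)(C)C(C)(C)C)CCC[C@H](O[Si](C)(C)C(C)(C)C)C[C@@H](O[Si](C)(C)C(C)(C)C)C[C@@H](O)C/C=C/[C@H](O)CCC[C@H](O[Si](C)(C)C(C)(C)C)CCC[C@H](O[Si](C)(C)C(C)(C)C)CCC[C@@H](O[Si](C)(C)C(C)(C)C)C[C@@H](O[Si](C)(C)C(C)(C)C)CCC/C(C)=C\C(=O)OC | intermediate
47 | methyl (2Z,7S,9R,13S,17S,21S,25S,27S,29S,33R,35R,36S)-7,9,13,17,27,29,33-heptakis(TBSO)-21,25-dihydroxy-35-(PMBO)-3,36-dimethyltetracont-2-enoate | CCCC[C@H](C)[C@H](OCc1ccc(OC)cc1)C[C@H](O[Si](C)(C)C(C)(C)C)CCC[C@H](O[Si](C)(C)C(C)(C)C)C[C@@H](O[Si](C)(C)C(C)(C)C)C[C@@H](O)CCC[C@H](O)CCC[C@H](O[Si](C)(C)C(C)(C)C)CCC[C@H](O[Si](C)(C)C(C)(C)C)CCC[C@@H](O[Si](C)(C)C(C)(C)C)C[C@@H](O[Si](C)(C)C(C)(C)C)CCC/C(C)=C\C(=O)OC | intermediate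
48 | methyl (2Z,7S,9R,13S,17R,21R,25S,27S,29S,33R,35R,36S)-7,9,13,17,21,25,27,29,33-nonakis(TBSO)-35-(PMBO)-3,36-dimethyltetracont-2-enoate | CCCC[C@H](C)[C@H](OCc1ccc(OC)cc1)C[C@H](O[Si](C)(C)C(C)(C)C)CCC[C@H](O[Si](C)(C)C(C)(C)C)C[C@@H](O[Si](C)(C)C(C)(C)C)C[C@@H](O[Si](C)(C)C(C)(C)C)CCC[C@H](O[Si](C)(C)C(C)(C)C)CCC[C@H](O[Si](C)(C)C(C)(C)C)CCC[C@H](O[Si](C)(C)C(C)(C)C)CCC[C@@H](O[Si](C)(C)C(C)(C)C)C[C@@H](O[Si](C)(C)C(C)(C)C)CCC/C(C)=C\C(=O)OC | intermediate
49 | methyl (2Z,7S,9R,13S,17R,21R,25S,27S,29S,33R,35R,36S)-7,9,13,17,21,25,27,29,33-nonakis(TBSO)-35-hydroxy-3,36-dimethyltetracont-2-enoate | CCCC[C@H](C)[C@H](O)C[C@H](O[Si](C)(C)C(C)(C)C)CCC[C@H](O[Si](C)(C)C(C)(C)C)C[C@@H](O[Si](C)(C)C(C)(C)C)C[C@@H](O[Si](C)(C)C(C)(C)C)CCC[C@H](O[Si](C)(C)C(C)(C)C)CCC[C@H](O[Si](C)(C)C(C)(C)C)CCC[C@H](O[Si](C)(C)C(C)(C)C)CCC[C@@H](O[Si](C)(C)C(C)(C)C)C[C@@H](O[Si](C)(C)C(C)(C)C)CCC/C(C)=C\C(=O)OC | intermediate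
50 | (2Z,7S,9R,13S,17R,21R,25S,27S,29S,33R,35R,36S)-7,9,13,17,21,25,27,29,33-nonakis(TBSO)-35-hydroxy-3,36-dimethyltetracont-2-enoic acid (seco acid) | CCCC[C@H](C)[C@H](O)C[C@H](O[Si](C)(C)C(C)(C)C)CCC[C@H](O[Si](C)(C)C(C)(C)C)C[C@@H](O[Si](C)(C)C(C)(C)C)C[C@@H](O[Si](C)(C)C(C)(C)C)CCC[C@H](O[Si](C)(C)C(C)(C)C)CCC[C@H](O[Si](C)(C)C(C)(C)C)CCC[C@H](O[Si](C)(C)C(C)(C)C)CCC[C@@H](O[Si](C)(C)C(C)(C)C)C[C@@H](O[Si](C)(C)C(C)(C)C)CCC/C(C)=C\C(=O)O | intermediate
51 | mixed anhydride of 50 with 2,4,6-trichlorobenzoic acid | CCCC[C@H](C)[C@H](O)C[C@H](O[Si](C)(C)C(C)(C)C)CCC[C@H](O[Si](C)(C)C(C)(C)C)C[C@@H](O[Si](C)(C)C(C)(C)C)C[C@@H](O[Si](C)(C)C(C)(C)C)CCC[C@H](O[Si](C)(C)C(C)(C)C)CCC[C@H](O[Si](C)(C)C(C)(C)C)CCC[C@H](O[Si](C)(C)C(C)(C)C)CCC[C@@H](O[Si](C)(C)C(C)(C)C)C[C@@H](O[Si](C)(C)C(C)(C)C)CCC/C(C)=C\C(=O)OC(=O)c1c(Cl)cc(Cl)cc1Cl | intermediate (not isolated)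
52 | (2Z,7S,9R,13S,17R,21R,25S,27S,29S,33R,35R,36S)-7,9,13,17,21,25,27,29,33-nonakis(TBSO)-3,36-dimethyltetracont-2-en-35-olide (nona-TBS macrolide) | CCCC[C@H](C)[C@H]1C[C@H](O[Si](C)(C)C(C)(C)C)CCC[C@H](O[Si](C)(C)C(C)(C)C)C[C@@H](O[Si](C)(C)C(C)(C)C)C[C@@H](O[Si](C)(C)C(C)(C)C)CCC[C@H](O[Si](C)(C)C(C)(C)C)CCC[C@H](O[Si](C)(C)C(C)(C)C)CCC[C@H](O[Si](C)(C)C(C)(C)C)CCC[C@@H](O[Si](C)(C)C(C)(C)C)C[C@@H](O[Si](C)(C)C(C)(C)C)CCC/C(C)=C\C(=O)O1 | intermediate
53 | (2Z,7S,9R,13S,17R,21R,25S,27S,29S,33R,35R,36S)-7,9,13,17,21,25,27,29,33-nonahydroxy-3,36-dimethyltetracont-2-en-35-olide (CNP0126363.4) | CCCC[C@H](C)[C@H]1C[C@H](O)CCC[C@H](O)C[C@@H](O)C[C@@H](O)CCC[C@H](O)CCC[C@H](O)CCC[C@H](O)CCC[C@@H](O)C[C@@H](O)CCC/C(C)=C\C(=O)O1 | target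

## Step count and risks

Total step count: 39. Longest linear sequence: 22 steps (from 22 and 23 through 39 to 53: steps 17–31 and 33–39). The west line from 3 (steps 2–16 and 33–39) is equally long.

**Step 33 (key step).**
- What may go wrong: loss of the order of addition, either by the boronate end engaging 21 before 39 arrives or by left-over dialkylborane reagent consuming 39, which gives symmetric double adducts of one aldehyde. Incomplete E/Z equilibration of the hydroboration adduct would erode the 21,22-anti relation. The second allylboration of the hindered β-silyloxy aldehyde may be slow, with loss of E and 1,5-anti selectivity.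
- Fallback: the same two bonds are made stepwise with an alkyne as the three-carbon unit, setting out from 39 and 21 and returning at 48.
  - Aldehyde 39 is propargylated with allenylboronic acid pinacol ester under a chiral BINOL-phosphoric acid (the antipode giving 25S) to the homopropargylic alcohol F1, which is silylated to the TBS ether F2.
  - The lithium acetylide of F2 adds to 21 at −78 °C and forms C21–C22 as the epimeric propargylic alcohols F3.
  - Oxidation gives the ynone F4, and Noyori transfer hydrogenation with RuCl[(R,R)-TsDPEN](p-cymene) in isopropanol gives the 21R propargylic alcohol F5.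
  - Excess diimide saturates the alkyne to the C21 alcohol F6, and silylation as in step 35 gives 48.

**Step 38 (macrolactonisation).**
- What may go wrong: Z-to-E isomerisation or deconjugation of the activated 3-methyl enoyl unit through reversible DMAP addition or vinylketene formation; slow acylation of the hindered C35 hydroxyl, letting oligomerisation compete.
- Fallback: the ester is made intermolecularly and the ring is closed at C3–C4, setting out from 17 and returning at 52.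
  - DDQ converts 17 into the C21 alcohol F7, and oxidation as in step 16 gives the alkenyl aldehyde F8.
  - The double allylboration of step 33 with 43, F8 and 39 gives the ene-diol F9, and silylation gives the nona-TBS ether F10.
  - DDQ frees the C35 alcohol F11, which is esterified (DCC, DMAP) with (Z)-3-iodobut-2-enoic acid F12, made from but-2-ynoic acid with NaI in AcOH, to the iodoenoate F13.
  - 9-BBN hydroborates only the terminal C4=C5 bond to the borane F14, and Pd(dppf)Cl2, AsPh3 and Cs2CO3 at high dilution close the ring to the 22,23-didehydro macrolide F15.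
  - Diimide as in step 34 then gives 52.

**Step 20 (C35 allylation).**
- What may go wrong: poor facial selectivity where the catalyst has to override the bias of the α-methyl group, and partial epimerisation at C36 through enolisation of the transient aldehyde at 100 °C.
- Fallback: from 26, oxidise (PhI(OAc)2, TEMPO) to the isolated aldehyde 27 and allylate at −78 °C with B-allylbis(isopinocampheyl)borane made from (−)-α-pinene. This stoichiometric reagent is known to dominate α-methyl aldehydes at low temperature, and the route is rejoined at 28.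

**Step 5 (and its repeats, steps 8 and 25).**
- What may go wrong: branched hydroformylation or alkene isomerisation along the chain, giving inseparable regioisomeric aldehydes.
- Fallback: from 8, cross-metathesis with acrolein (second-generation Hoveyda–Grubbs catalyst) gives the enal F16, and conjugate reduction with [(Ph3P)CuH]6 gives 9. The same two operations apply to 11 and 32.

**Step 29 (and its siblings, steps 12 and 23).**
- What may go wrong: β-elimination of the silyloxy or PMB-oxy group from the aldehyde under carbonate at 100 °C before the allyl group is delivered, silyl migration during the long heating, or erosion of 1,3-diastereocontrol by the β-oxygenated centre.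
- Fallback: from aldehyde 36, allylate at −78 °C without base with B-allylbis(isopinocampheyl)borane made from (+)-α-pinene, a stoichiometric reagent-controlled allylboration, rejoining at 37. Aldehydes 15 and 30 are treated likewise with the reagent from (+)-α-pinene and (−)-α-pinene respectively, rejoining at 16 and 31.

## Further compounds

F1 | step 33 | C25–C40 homopropargylic alcohol (25S), 27,29,33-tris-TBS, 35-PMB | CCCC[C@H](C)[C@H](OCc1ccc(OC)cc1)C[C@H](O[Si](C)(C)C(C)(C)C)CCC[C@H](O[Si](C)(C)C(C)(C)C)C[C@@H](O[Si](C)(C)C(C)(C)C)C[C@@H](O)CC#C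
F2 | step 33 | TBS ether of F1 (C22–C40 terminal alkyne) | CCCC[C@H](C)[C@H](OCc1ccc(OC)cc1)C[C@H](O[Si](C)(C)C(C)(C)C)CCC[C@H](O[Si](C)(C)C(C)(C)C)C[C@@H](O[Si](C)(C)C(C)(C)C)C[C@@H](O[Si](C)(C)C(C)(C)C)CC#C
F3 | step 33 | C1–C40 22-yn-21-ol, both C21 epimers | CCCC[C@H](C)[C@H](OCc1ccc(OC)cc1)C[C@H](O[Si](C)(C)C(C)(C)C)CCC[C@H](O[Si](C)(C)C(C)(C)C)C[C@@H](O[Si](C)(C)C(C)(C)C)C[C@@H](O[Si](C)(C)C(C)(C)C)CC#CC(O)CCC[C@H](O[Si](C)(C)C(C)(C)C)CCC[C@H](O[Si](C)(C)C(C)(C)C)CCC[C@@H](O[Si](C)(C)C(C)(C)C)C[C@@H](O[Si](C)(C)C(C)(C)C)CCC/C(C)=C\C(=O)OC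
F4 | step 33 | C1–C40 22-yn-21-one | CCCC[C@H](C)[C@H](OCc1ccc(OC)cc1)C[C@H](O[Si](C)(C)C(C)(C)C)CCC[C@H](O[Si](C)(C)C(C)(C)C)C[C@@H](O[Si](C)(C)C(C)(C)C)C[C@@H](O[Si](C)(C)C(C)(C)C)CC#CC(=O)CCC[C@H](O[Si](C)(C)C(C)(C)C)CCC[C@H](O[Si](C)(C)C(C)(C)C)CCC[C@@H](O[Si](C)(C)C(C)(C)C)C[C@@H](O[Si](C)(C)C(C)(C)C)CCC/C(C)=C\C(=O)OC
F5 | step 33 | C1–C40 (21R)-22-yn-21-ol | CCCC[C@H](C)[C@H](OCc1ccc(OC)cc1)C[C@H](O[Si](C)(C)C(C)(C)C)CCC[C@H](O[Si](C)(C)C(C)(C)C)C[C@@H](O[Si](C)(C)C(C)(C)C)C[C@@H](O[Si](C)(C)C(C)(C)C)CC#C[C@H](O)CCC[C@H](O[Si](C)(C)C(C)(C)C)CCC[C@H](O[Si](C)(C)C(C)(C)C)CCC[C@@H](O[Si](C)(C)C(C)(C)C)C[C@@H](O[Si](C)(C)C(C)(C)C)CCC/C(C)=C\C(=O)OC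
F6 | step 33 | C1–C40 saturated C21 alcohol, 25-TBS | CCCC[C@H](C)[C@H](OCc1ccc(OC)cc1)C[C@H](O[Si](C)(C)C(C)(C)C)CCC[C@H](O[Si](C)(C)C(C)(C)C)C[C@@H](O[Si](C)(C)C(C)(C)C)C[C@@H](O[Si](C)(C)C(C)(C)C)CCC[C@H](O)CCC[C@H](O[Si](C)(C)C(C)(C)C)CCC[C@H](O[Si](C)(C)C(C)(C)C)CCC[C@@H](O[Si](C)(C)C(C)(C)C)C[C@@H](O[Si](C)(C)C(C)(C)C)CCC/C(C)=C\C(=O)OC
F7 | step 38 | C4–C21 alkenol (C21 alcohol, C4=C5 alkene, four TBS ethers) | OCCCC[C@H](O[Si](C)(C)C(C)(C)C)CCC[C@H](O[Si](C)(C)C(C)(C)C)CCC[C@@H](O[Si](C)(C)C(C)(C)C)C[C@@H](O[Si](C)(C)C(C)(C)C)CC=C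
F8 | step 38 | C4–C21 alkenyl aldehyde | O=CCCC[C@H](O[Si](C)(C)C(C)(C)C)CCC[C@H](O[Si](C)(C)C(C)(C)C)CCC[C@@H](O[Si](C)(C)C(C)(C)C)C[C@@H](O[Si](C)(C)C(C)(C)C)CC=C
F9 | step 38 | C4–C40 (E)-22-ene-21,25-diol with C4=C5 alkene | CCCC[C@H](C)[C@H](OCc1ccc(OC)cc1)C[C@H](O[Si](C)(C)C(C)(C)C)CCC[C@H](O[Si](C)(C)C(C)(C)C)C[C@@H](O[Si](C)(C)C(C)(C)C)C[C@@H](O)C/C=C/[C@H](O)CCC[C@H](O[Si](C)(C)C(C)(C)C)CCC[C@H](O[Si](C)(C)C(C)(C)C)CCC[C@@H](O[Si](C)(C)C(C)(C)C)C[C@@H](O[Si](C)(C)C(C)(C)C)CC=C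
F10 | step 38 | nona-TBS ether of F9 (35-PMB) | CCCC[C@H](C)[C@H](OCc1ccc(OC)cc1)C[C@H](O[Si](C)(C)C(C)(C)C)CCC[C@H](O[Si](C)(C)C(C)(C)C)C[C@@H](O[Si](C)(C)C(C)(C)C)C[C@@H](O[Si](C)(C)C(C)(C)C)C/C=C/[C@H](O[Si](C)(C)C(C)(C)C)CCC[C@H](O[Si](C)(C)C(C)(C)C)CCC[C@H](O[Si](C)(C)C(C)(C)C)CCC[C@@H](O[Si](C)(C)C(C)(C)C)C[C@@H](O[Si](C)(C)C(C)(C)C)CC=C
F11 | step 38 | C35 alcohol from F10 | CCCC[C@H](C)[C@H](O)C[C@H](O[Si](C)(C)C(C)(C)C)CCC[C@H](O[Si](C)(C)C(C)(C)C)C[C@@H](O[Si](C)(C)C(C)(C)C)C[C@@H](O[Si](C)(C)C(C)(C)C)C/C=C/[C@H](O[Si](C)(C)C(C)(C)C)CCC[C@H](O[Si](C)(C)C(C)(C)C)CCC[C@H](O[Si](C)(C)C(C)(C)C)CCC[C@@H](O[Si](C)(C)C(C)(C)C)C[C@@H](O[Si](C)(C)C(C)(C)C)CC=C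
F12 | step 38 | (Z)-3-iodobut-2-enoic acid | I/C(C)=C\C(=O)O
F13 | step 38 | C35 (Z)-3-iodobut-2-enoate of F11 | CCCC[C@H](C)[C@H](OC(=O)/C=C(/C)I)C[C@H](O[Si](C)(C)C(C)(C)C)CCC[C@H](O[Si](C)(C)C(C)(C)C)C[C@@H](O[Si](C)(C)C(C)(C)C)C[C@@H](O[Si](C)(C)C(C)(C)C)C/C=C/[C@H](O[Si](C)(C)C(C)(C)C)CCC[C@H](O[Si](C)(C)C(C)(C)C)CCC[C@H](O[Si](C)(C)C(C)(C)C)CCC[C@@H](O[Si](C)(C)C(C)(C)C)C[C@@H](O[Si](C)(C)C(C)(C)C)CC=C
F14 | step 38 | C4 B-alkyl-9-BBN derivative of F13 | CCCC[C@H](C)[C@H](OC(=O)/C=C(/C)I)C[C@H](O[Si](C)(C)C(C)(C)C)CCC[C@H](O[Si](C)(C)C(C)(C)C)C[C@@H](O[Si](C)(C)C(C)(C)C)C[C@@H](O[Si](C)(C)C(C)(C)C)C/C=C/[C@H](O[Si](C)(C)C(C)(C)C)CCC[C@H](O[Si](C)(C)C(C)(C)C)CCC[C@H](O[Si](C)(C)C(C)(C)C)CCC[C@@H](O[Si](C)(C)C(C)(C)C)C[C@@H](O[Si](C)(C)C(C)(C)C)CCCB1C2CCCC1CCC2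
F15 | step 38 | (22E)-22,23-didehydro nona-TBS macrolide | CCCC[C@H](C)[C@H]1C[C@H](O[Si](C)(C)C(C)(C)C)CCC[C@H](O[Si](C)(C)C(C)(C)C)C[C@@H](O[Si](C)(C)C(C)(C)C)C[C@@H](O[Si](C)(C)C(C)(C)C)C/C=C/[C@H](O[Si](C)(C)C(C)(C)C)CCC[C@H](O[Si](C)(C)C(C)(C)C)CCC[C@H](O[Si](C)(C)C(C)(C)C)CCC[C@@H](O[Si](C)(C)C(C)(C)C)C[C@@H](O[Si](C)(C)C(C)(C)C)CCC/C(C)=C\C(=O)O1
F16 | step 5 | (S,E)-5-(TBSO)-9-(PMBO)non-2-enal | COc1ccc(COCCCC[C@H](O[Si](C)(C)C(C)(C)C)C/C=C/C=O)cc1
F0 | step 20 | none | none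
F0 | step 29 | none | none
A1 | alternative 1 | C35 (Z)-3-iodobut-2-enoate of the C4–C40 nona-TBS polyol with C4=C5 alkene | CCCC[C@H](C)[C@H](OC(=O)/C=C(/C)I)C[C@H](O[Si](C)(C)C(C)(C)C)CCC[C@H](O[Si](C)(C)C(C)(C)C)C[C@@H](O[Si](C)(C)C(C)(C)C)C[C@@H](O[Si](C)(C)C(C)(C)C)CCC[C@H](O[Si](C)(C)C(C)(C)C)CCC[C@H](O[Si](C)(C)C(C)(C)C)CCC[C@H](O[Si](C)(C)C(C)(C)C)CCC[C@@H](O[Si](C)(C)C(C)(C)C)C[C@@H](O[Si](C)(C)C(C)(C)C)CC=C
A2 | alternative 1 | nona-TBS ether of the target macrolide (identical with 52) | CCCC[C@H](C)[C@H]1C[C@H](O[Si](C)(C)C(C)(C)C)CCC[C@H](O[Si](C)(C)C(C)(C)C)C[C@@H](O[Si](C)(C)C(C)(C)C)C[C@@H](O[Si](C)(C)C(C)(C)C)CCC[C@H](O[Si](C)(C)C(C)(C)C)CCC[C@H](O[Si](C)(C)C(C)(C)C)CCC[C@H](O[Si](C)(C)C(C)(C)C)CCC[C@@H](O[Si](C)(C)C(C)(C)C)C[C@@H](O[Si](C)(C)C(C)(C)C)CCC/C(C)=C\C(=O)O1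
A3 | alternative 2 | 2-(tert-butyldimethylsilyl)-1,3-dithiane | CC(C)(C)[Si](C)(C)C1SCCCS1
A4 | alternative 2 | west C4–C26 epoxide (C25–C26 oxirane, five TBS ethers, C4=C5 alkene) | C1O[C@H]1CCC[C@H](O[Si](C)(C)C(C)(C)C)CCC[C@H](O[Si](C)(C)C(C)(C)C)CCC[C@H](O[Si](C)(C)C(C)(C)C)CCC[C@@H](O[Si](C)(C)C(C)(C)C)C[C@@H](O[Si](C)(C)C(C)(C)C)CC=C
A5 | alternative 2 | east C28–C40 epoxide (C28–C29 oxirane, 33-TBS, 35-PMB) | CCCC[C@H](C)[C@H](OCc1ccc(OC)cc1)C[C@H](O[Si](C)(C)C(C)(C)C)CCC[C@H]1CO1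
A6 | alternative 2 | C4–C40 chain with C27 1,3-dithiane, C25 TBS ether and free C29 hydroxyl | CCCC[C@H](C)[C@H](OCc1ccc(OC)cc1)C[C@H](O[Si](C)(C)C(C)(C)C)CCC[C@H](O)CC1(SCCCS1)C[C@@H](O[Si](C)(C)C(C)(C)C)CCC[C@H](O[Si](C)(C)C(C)(C)C)CCC[C@H](O[Si](C)(C)C(C)(C)C)CCC[C@H](O[Si](C)(C)C(C)(C)C)CCC[C@@H](O[Si](C)(C)C(C)(C)C)C[C@@H](O[Si](C)(C)C(C)(C)C)CC=C
A7 | alternative 3 | ester-linked diene (C35 ester of the C1–C19 acid with the C20–C40 alcohol; allyl on C17, vinyl on C21) | C=CC[C@H](O[Si](C)(C)C(C)(C)C)CCC[C@H](O[Si](C)(C)C(C)(C)C)CCC[C@@H](O[Si](C)(C)C(C)(C)C)C[C@@H](O[Si](C)(C)C(C)(C)C)CCC/C(C)=C\C(=O)O[C@@H]([C@@H](C)CCCC)C[C@H](O[Si](C)(C)C(C)(C)C)CCC[C@H](O[Si](C)(C)C(C)(C)C)C[C@@H](O[Si](C)(C)C(C)(C)C)C[C@@H](O[Si](C)(C)C(C)(C)C)CCC[C@H](O[Si](C)(C)C(C)(C)C)C=C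
A8 | alternative 3 | 19,20-didehydro macrolide nona-TBS ether (E isomer drawn) | CCCC[C@H](C)[C@H]1C[C@H](O[Si](C)(C)C(C)(C)C)CCC[C@H](O[Si](C)(C)C(C)(C)C)C[C@@H](O[Si](C)(C)C(C)(C)C)C[C@@H](O[Si](C)(C)C(C)(C)C)CCC[C@H](O[Si](C)(C)C(C)(C)C)/C=C/C[C@H](O[Si](C)(C)C(C)(C)C)CCC[C@H](O[Si](C)(C)C(C)(C)C)CCC[C@@H](O[Si](C)(C)C(C)(C)C)C[C@@H](O[Si](C)(C)C(C)(C)C)CCC/C(C)=C\C(=O)O1
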